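The earlier runs and the new flask stem from a simulated flask for substances that don't exist.

- You want to know which flask holds the most X at 25 h, and how much X stands in the first and the last.

| flask | E | Z | D | remark | time |
|---|---|---|---|---|---|
| elm | 0.11 M | 1.5 equiv | 10 mol% | run made earlier |  |
| violet | 0.050 M | 1.50 equiv | 15 mol% |  | 25 h |
| amber | 0.20 M | 2.20 equiv | 10 mol% |  | 25 h |
| grey | 0.060 M | 1.50 equiv | 10 mol% |  | 25 h |
| green | 0.10 M | 1.50 equiv | 10 mol% |  | 25 h |
| ochre | 0.030 M | 6.00 equiv | 10 mol% |  | 25 h |

elm run (percent of the E charged)

| time / h | X / % | E / % |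
|---|---|---|
| 2.00 | 6.9 | 90.9 |
| 5.00 | 14.0 | 76.7 |
| 10.0 | 23.2 | 62.1 |
| 15.0 | 29.2 | 51.1 |

(standard deviation of a reading: 0.3 percentage points)

- no earlier run changes the charge of D; that part of a forecast is a guess

- the flasks by amount of X, in percent of the E charged, highest first, at 25 h (violet / amber / grey / green / ochre)
- the amount of X, in percent of the E charged of the flask you put first, at 25 h
- the amount of X, in percent of the E charged of the flask you put last, at 25 h

- Elm is the flask to read: by 15.0 h it has lost 48.9% of its E, yet X stands at 29.2%, so part of the lost E is in something you cannot read.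
- Carry one number, the X share, which is X divided by the E gone: 0.597. At 5.00 h it reads 0.601 and at 10.0 h 0.612, so these readings stay about level while E keeps going.
- Don't lean on the reading at 2.00 h: its share of 0.758 stands higher than the later ones, so the share read later is not the share of the first hours.
- My own reckoning is that if the share holds, X in a flask is the share times its E gone, so ranking X means ranking E gone, and I expect X to end near 59.7% of the charge.
- The forecast says amber > green > violet > ochre > grey, with 72% first and 14% last, on the assumption that “the side path is first order in E”.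
- Here my reckoning differs: at my share, 72% needs 121% of the charge gone, more than was charged.
- The flasks give amber > ochre > green > violet > grey, with 54.3% first and 28.5% last.

    Z + D → G (k = 0.00130 M⁻¹ s⁻¹)
    E + G ⇌ J (K = 5.50 M⁻¹, k = 0.0120 M⁻¹ s⁻¹)
    J ⇌ D + X (K = 0.110 M, k = 0.0540 s⁻¹)
    X ⇌ Q (K = 0.660, k = 1.70 × 10⁻⁴ s⁻¹)
    Z → L (k = 3.30 × 10⁻⁸ s⁻¹)

- In amber, X turning into Q, forward step alone, has a half-life of 1.1 h, shorter than the 25 h of the run. At that time amber holds 54.3% X beside 35.4% Q, and the share times its E gone gives 54.0%. A further flask, like grey but with 6.00 equiv of Z, has 12% of its E left, so the share gives 52.5%. Its X stands at 53.2%.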